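All runs stem from a simulated flask with constants of no real substance; scatter was added.

Each substrate is charged at 0.40 M, so each opens the ledger with half of the two together. The question is what the excess costs in right-handed substrate.

| flask | left-handed substrate | right-handed substrate | partner | precatalyst | remark | time |
|---|---|---|---|---|---|---|
| Friday's | 0.20 M | 0.20 M | 3 equiv | 3 mol% | run made earlier |  |
| Saturday's | 0.80 M | 0.80 M | 3 equiv | 3 mol% | run made earlier |  |
| Tuesday's | 0.40 M | 0.40 M | 3 equiv | 6 mol% | run made earlier |  |
| flask | 0.40 M | 0.40 M | 3.00 equiv | 3 mol% |  | 10 d |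

| run | time / d | right-handed substrate / % | left-handed substrate / % |
|---|---|---|---|
| Friday's | 1.04 | 50.1 | 46.6 |
| Friday's | 3.00 | 47.5 | 31.0 |
| Friday's | 5.00 | 46.1 | 16.5 |
| Friday's | 8.00 | 42.2 | 4.6 |
| Saturday's | 1.04 | 48.7 | 37.3 |
| Saturday's | 3.00 | 40.7 | 4.7 |
| Saturday's | 5.00 | 30.6 | 0.5 |
| Saturday's | 8.00 | 18.1 | 0.5 |
| Tuesday's | 2.08 | 44.6 | 16.0 |
| Tuesday's | 4.00 | 37.0 | 1.1 |
| Tuesday's | 6.00 | 29.1 | 0 |
| Tuesday's | 8.00 | 22.7 | 0.2 |

(each reading ± 0.5 percentage points)

1. whether the excess of right-handed substrate over left-handed substrate among what is left of the two reaches 99% by 10 d (yes / no)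
2. the highest excess of right-handed substrate over left-handed substrate among what is left of the two up to 10 d

- free catalyst is single-handed; left-handed substrate and right-handed substrate are mirror images of each other, charged as a racemate, each of them at the stated concentration

1. **The account.** The left-handed substrate is the limiting reagent of the resolution. Saturday's run reads 0.5% of it beside 30.6% right-handed substrate at 5.00 d.

2. **The fork.** The selectivity factor s is the logarithm of the fraction of left-handed substrate left, divided by the same logarithm for right-handed substrate. The latest clear readings give 14.1 on Friday, 11.5 on Saturday and 12.7 on Tuesday. Their mean is s = 12.7. So a molecule reacting from an equal mixture is left-handed with chance 92.7%.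

3. **The books at 99%.** The right-handed substrate left must be 31.9%, so 18.1% has been spent. The left-handed substrate left is 0.160%, below the scatter of 0.5 percentage points.

4. **The clock.** The flask's concentration lies between Friday's and Saturday's at the same loading. The mean of their right-handed readings at 8.00 d is 30.2%, lower than the price. My reckoning therefore says yes, with about 99.5% excess by then.

The forecast says yes and 99.8%, within 98.5% to 100%, and finds “no sign of catalyst death”.

The flask gives yes and 99.8%. It reaches 99% at 8.23 d, with 31.9% right-handed substrate left.

    free catalyst + left-handed substrate ⇌ catalyst intermediate A (K = 68.1 L mol⁻¹, k = 139 L mol⁻¹ h⁻¹)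
    free catalyst + right-handed substrate ⇌ catalyst intermediate B (K = 28.0 L mol⁻¹, k = 14.0 L mol⁻¹ h⁻¹)
    partner + catalyst intermediate A → free catalyst + left-handed product (k = 1.18 L mol⁻¹ h⁻¹)
    partner + catalyst intermediate B → free catalyst + right-handed product (k = 0.191 L mol⁻¹ h⁻¹)
    left-handed product ⇌ right-handed product (k = 0.0645 h⁻¹)
    2 free catalyst ⇌ resting dimer, settled at all times (K = 1400 L mol⁻¹)
    precatalyst → free catalyst (k = 0.0186 h⁻¹)

At 10.0 d the flask keeps 55% of its right-handed charge, for which s gives 0.0537% of the left-handed charge; the flask holds 0.050%. The run with twice the partner ends at >99.9%, so by s its right-handed substrate stands below 31.9%. The largest single effect on the excess in this flask belongs to the path from free catalyst and left-handed substrate to catalyst intermediate A, both ways. With that path the excess at 10.0 d is 99.8%; the same flask without it ends at −45.9%.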